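## Retrosynthetic overview
1. Target 19 ⇐ hydroxy acetate 17, by moving the acetyl group from O14 to O15 and oxidising C14–OH.
2. 17 ⇐ furan aldehyde 13 (key step). Opening the furan gives a (Z)-ene-dione, and two aldol closures at C4 follow in one flask: C4–C15 (cyclopentenone), then C4=C5 (12-membered ring).
3. 13 ⇐ oxolane olefin 6 + furyl homoallylic acetate 10, joined at C11–C12 by cross-metathesis/hydrogenation, then glycol cleavage.
4. 6 ⇐ geraniol, by Sharpless epoxidation (C6), ozonolysis, reverse prenylation (C9, quaternary C10) and invertive 5-exo epoxide opening. 10 ⇐ anti-crotylboration of 4,5-dimethylfurfural (C13, sacrificial C14).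
5. Ring order: oxolane first, then cyclopentenone and macrocycle together.

Assumption: locants follow jatrophane numbering (C15 = acetoxy carbon, C14 = adjacent ketone, C13 = CHMe, C10 = CMe2, C9/C6 = oxolane carbons, C4=C5 = exocyclic alkene, C3 = enone C=O). Chiral ligands, catalysts and (+)-Ipc2BH are bought or made in situ from (−)-α-pinene.

## Route

Step 1
Reactants: 1 geraniol
Product: 2 (2R,3R)-2,3-epoxygeraniol
Conditions: Ti(OiPr)4 (5 mol %), D-(−)-DIPT (7 mol %), t-BuOOH, 4 Å MS, CH2Cl2, −20 °C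
Reagents that add atoms: tert-butyl hydroperoxide CC(C)(C)OO
Why: Katsuki–Sharpless asymmetric epoxidation with D-(−)-tartrate epoxidises only the allylic alkene and gives the (2R,3R)-epoxide, which fixes C6 as R for inversion in step 3.

Step 2
Reactants: 2 (2R,3R)-2,3-epoxygeraniol
Product: 3 3-[(2R,3R)-3-(hydroxymethyl)-2-methyloxiran-2-yl]propanal
Conditions: O3, CH2Cl2/MeOH, −78 °C; Me2S
Reagents that add atoms: ozone [O-][O+]=O
Why: Ozonolysis with reductive work-up cleaves the only remaining alkene to the C9 aldehyde, and the epoxide and alcohol are inert to it.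

Step 3
Reactants: 3 3-[(2R,3R)-3-(hydroxymethyl)-2-methyloxiran-2-yl]propanal; 4 3-methylbuta-1,2-diene
Product: 6 (1R)-1-[(2S,5S)-2-methyl-5-(2-methylbut-3-en-2-yl)oxolan-2-yl]ethane-1,2-diol, via epoxy homoallylic alcohol 5 (not isolated)
Conditions: (+)-Ipc2BH, 4, THF, −25 → 0 °C; 3, Et2O, −78 °C; NaBO3·4H2O, THF/H2O; CSA (10 mol %), CH2Cl2, 0 °C
Reagents that add atoms: none
Why: Brown asymmetric allylboration with the B-prenyl reagent attacks through its γ-carbon in a chair transition state, which builds quaternary C10 and sets C9 as S under reagent control, and the acid-catalysed 5-exo epoxide opening at tertiary C6 then proceeds with inversion (R→S) to give the trans-2,5-oxolane.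

Step 4
Reactants: 7 4,5-dimethylfuran-2-carbaldehyde; 8 (E)-crotylboronic acid pinacol ester
Product: 9 (1R,2R)-1-(4,5-dimethylfuran-2-yl)-2-methylbut-3-en-1-ol
Conditions: (R)-TRIP (5 mol %), toluene, −30 °C
Reagents that add atoms: none
Why: Chiral phosphoric acid-catalysed crotylboration passes through a closed chair transition state, so the E-boronate gives the anti adduct and the catalyst selects the aldehyde face, which sets permanent C13 (R) and sacrificial C14 (R).

Step 5
Reactants: 9 (1R,2R)-1-(4,5-dimethylfuran-2-yl)-2-methylbut-3-en-1-ol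
Product: 10 (1R,2R)-1-(4,5-dimethylfuran-2-yl)-2-methylbut-3-enyl acetate
Conditions: Ac2O, Et3N, DMAP (cat.), CH2Cl2, 0 °C → rt
Reagents that add atoms: acetic anhydride CC(=O)OC(C)=O
Why: DMAP-catalysed acetylation blocks an Achmatowicz pathway in step 8 and installs the acetyl group that ends up on O15, without touching any stereocentre.

Step 6
Reactants: 6 (1R)-1-[(2S,5S)-2-methyl-5-(2-methylbut-3-en-2-yl)oxolan-2-yl]ethane-1,2-diol; 10 (1R,2R)-1-(4,5-dimethylfuran-2-yl)-2-methylbut-3-enyl acetate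
Product: 12 saturated C11–C12 coupled diol acetate, via E-alkene 11 (not isolated)
Conditions: 10 (2.5 equiv), Hoveyda–Grubbs II (10 mol %), toluene, 70 °C; then H2 (50 bar), MeOH, Et3N, 60 °C
Reagents that add atoms: none
Why: Selective olefin cross-metathesis pairs a vinyl group on a quaternary carbon, which does not homodimerise, with a more reactive branched olefin, and the spent ruthenium then acts as the hydrogenation catalyst for the new alkene (tandem metathesis–hydrogenation) while furan, acetate, diol and all stereocentres remain untouched.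

Step 7
Reactants: 12 saturated C11–C12 coupled diol acetate
Product: 13 (1R,2R)-1-(4,5-dimethylfuran-2-yl)-5-[(2S,5S)-5-formyl-5-methyloxolan-2-yl]-2,5-dimethylhexyl acetate
Conditions: NaIO4, THF/H2O (pH 7), 0 °C
Reagents that add atoms: none
Why: Malaprade glycol cleavage releases the non-enolisable α-alkoxy aldehyde C5, so C6 cannot epimerise and the furan tolerates periodate.

Step 8
Reactants: 13 (1R,2R)-1-(4,5-dimethylfuran-2-yl)-5-[(2S,5S)-5-formyl-5-methyloxolan-2-yl]-2,5-dimethylhexyl acetate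
Product: 17 macrocyclic 15-hydroxy 14-acetate, via Z-enedione 14 (not isolated), via silyloxycyclopentenone aldehyde 15 (not isolated), via macrocyclic silyl ether 16 (not isolated)
Conditions: O2, methylene blue, hν, CH2Cl2/MeOH, −30 °C; Me2S; evaporate; slow addition to TMSOTf/i-Pr2NEt, CH2Cl2 (final 1 mM), −78 → 0 °C; DBU, 0 °C → rt; citric acid, MeOH
Reagents that add atoms: oxygen O=O
Why: Proposed new method: singlet-oxygen [4+2] addition to the trialkylfuran and Me2S reduction unmask the (Z)-ene-1,4-dione 14, TMSOTf/i-Pr2NEt silylates the fastest-enolising site (the C4 methyl ketone) and this enol silane closes on the neighbouring C15 ketone (5-enolexo Mukaiyama aldol, polar Felkin–Anh attack anti to the acetoxy group of the 14R centre, which sets C15) to give 15, whose only remaining enolisable position (C4H2) is silylated again and adds at high dilution to the activated non-enolisable C5 aldehyde, and DBU-induced E1cB loss of silanol gives the ring-imposed E-alkylidene, so the cyclopentenone and the 12-membered carbocycle form in one flask; the closest known reaction types are the one-pot furan photooxygenation/intramolecular aldol route to 4-hydroxycyclopent-2-enones, one-pot enol-silane formation/Mukaiyama aldol with TMSOTf and an amine, and macrocyclising Mukaiyama aldol reactions.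

Step 9
Reactants: 17 macrocyclic 15-hydroxy 14-acetate
Product: 19 target CNP0144863.1, via 15-acetate 14-alcohol 18 (not isolated)
Conditions: SO3·pyridine, DMSO, Et3N (excess), CH2Cl2, 0 °C → rt
Reagents that add atoms: none
Why: Proposed new method: Et3N equilibrates the vicinal hydroxy acetate by 1,2-O→O acetyl migration through a five-membered orthoester anion, only isomer 18 with a free secondary C14–OH can be oxidised under the same Parikh–Doering conditions, and the equilibrium therefore drains irreversibly to the α-acetoxy ketone without touching C15, C13, C9 or C6; the closest known reaction types are base-mediated acyl migration in 1,2-diol monoesters and Parikh–Doering oxidation.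

## Compound list
1 | geraniol, (2E)-3,7-dimethylocta-2,6-dien-1-ol | CC(C)=CCC/C(C)=C/CO | starting material
2 | [(2R,3R)-3-methyl-3-(4-methylpent-3-en-1-yl)oxiran-2-yl]methanol | OC[C@H]1O[C@]1(C)CCC=C(C)C | intermediate
3 | 3-[(2R,3R)-3-(hydroxymethyl)-2-methyloxiran-2-yl]propanal | OC[C@H]1O[C@]1(C)CCC=O | intermediate
4 | 3-methylbuta-1,2-diene | CC(C)=C=C | starting material
5 | (3S)-1-[(2R,3R)-3-(hydroxymethyl)-2-methyloxiran-2-yl]-4,4-dimethylhex-5-en-3-ol | OC[C@H]1O[C@]1(C)CC[C@H](O)C(C)(C)C=C | intermediate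
6 | (1R)-1-[(2S,5S)-2-methyl-5-(2-methylbut-3-en-2-yl)oxolan-2-yl]ethane-1,2-diol | OC[C@@H](O)[C@]1(C)CC[C@H](O1)C(C)(C)C=C | intermediate
7 | 4,5-dimethylfuran-2-carbaldehyde | O=Cc1cc(C)c(C)o1 | starting material
8 | (E)-crotylboronic acid pinacol ester | C/C=C/CB1OC(C)(C)C(C)(C)O1 | starting material
9 | (1R,2R)-1-(4,5-dimethylfuran-2-yl)-2-methylbut-3-en-1-ol | C=C[C@@H](C)[C@@H](O)c1cc(C)c(C)o1 | intermediate
10 | (1R,2R)-1-(4,5-dimethylfuran-2-yl)-2-methylbut-3-enyl acetate | C=C[C@@H](C)[C@@H](OC(C)=O)c1cc(C)c(C)o1 | intermediate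
11 | (E)-C11=C12 cross-metathesis product (5R,6S,9S,13R,14R) | OC[C@@H](O)[C@]1(C)CC[C@H](O1)C(C)(C)/C=C/[C@@H](C)[C@@H](OC(C)=O)c1cc(C)c(C)o1 | intermediate
12 | (1R,2R)-5-{(2S,5S)-5-[(1R)-1,2-dihydroxyethyl]-5-methyloxolan-2-yl}-1-(4,5-dimethylfuran-2-yl)-2,5-dimethylhexyl acetate | OC[C@@H](O)[C@]1(C)CC[C@H](O1)C(C)(C)CC[C@@H](C)[C@@H](OC(C)=O)c1cc(C)c(C)o1 | intermediate
13 | (1R,2R)-1-(4,5-dimethylfuran-2-yl)-5-[(2S,5S)-5-formyl-5-methyloxolan-2-yl]-2,5-dimethylhexyl acetate | O=C[C@]1(C)CC[C@H](O1)C(C)(C)CC[C@@H](C)[C@@H](OC(C)=O)c1cc(C)c(C)o1 | intermediate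
14 | aldehyde 13 with the furan opened to the (Z)-CH3C(=O)–C(CH3)=CH–C(=O)– unit (6S,9S,13R,14R) | O=C[C@]1(C)CC[C@H](O1)C(C)(C)CC[C@@H](C)[C@@H](OC(C)=O)C(=O)/C=C(/C)C(C)=O | intermediate
15 | 4-(trimethylsilyloxy)-2-methylcyclopent-2-enone carrying the (14R)-acetoxy side chain and the free C5 aldehyde (C15 reads R by CIP while C4 is CH2, with the same spatial arrangement as 15S in 17) | O=C[C@]1(C)CC[C@H](O1)C(C)(C)CC[C@@H](C)[C@@H](OC(C)=O)[C@]1(O[Si](C)(C)C)C=C(C)C(=O)C1 | intermediate
16 | macrocyclic (4E)-dienone, 15-O-TMS, 14-O-acetyl (6S,9S,13R,14R,15S) | C[Si](C)(C)O[C@@]12C=C(C)C(=O)/C1=C/[C@]1(C)CC[C@H](O1)C(C)(C)CC[C@@H](C)[C@H]2OC(C)=O | intermediate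
17 | macrocyclic (4E)-dienone, 15-hydroxy, 14-O-acetyl (6S,9S,13R,14R,15S) | O[C@@]12C=C(C)C(=O)/C1=C/[C@]1(C)CC[C@H](O1)C(C)(C)CC[C@@H](C)[C@H]2OC(C)=O | intermediate
18 | macrocyclic (4E)-dienone, 15-O-acetyl, 14-hydroxy (6S,9S,13R,14R,15S) | CC(=O)O[C@@]12C=C(C)C(=O)/C1=C/[C@]1(C)CC[C@H](O1)C(C)(C)CC[C@@H](C)[C@H]2O | intermediate
19 | CNP0144863.1, (4E,6S,9S,13R,15S)-15-acetoxy-6,9-epoxyjatropha-1,4-diene-3,14-dione | CC(=O)O[C@@]12C=C(C)C(=O)/C1=C/[C@]1(C)CC[C@H](O1)C(C)(C)CC[C@@H](C)C2=O | target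

## Step count and risks
- Total steps: 9.
- Longest linear sequence: 7 (steps 1, 2, 3, 6, 7, 8, 9).

**Most likely to fail, first: step 8.** The macrocyclising second aldol may lose to oligomerisation or to decomposition of the 4-oxycyclopentenone. The fallback sets out from 6 and 10 and comes back at 17, and it closes the large ring by metathesis instead of aldol.
- Compound 6 is cleaved with NaIO4 to (2S,5S)-2-methyl-5-(2-methylbut-3-en-2-yl)oxolane-2-carbaldehyde F1.
- The furan oxidation/TMSOTf sequence is run on 10 at normal concentration with F1 as the external aldehyde. This gives the open cross-conjugated dienone diene F2.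
- Ring-closing metathesis at C11=C12 gives the macrocyclic triene F3.
- Diimide reduces only the isolated disubstituted alkene of F3 and delivers 17.

**Second: step 9.** The acetyl shift to the tertiary oxygen may be too unfavourable or too slow. The fallback sets out from 17 and comes back at 19.
- Methanolysis (K2CO3, MeOH, 0 °C) gives the macrocyclic 14,15-diol F4.
- Dess–Martin oxidation of the only secondary alcohol gives the 15-hydroxy 14-ketone F5.
- Acetylation of the tertiary α-ketol (Ac2O, DMAP or Sc(OTf)3) gives 19.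

**Third: step 6.** Both olefins are hindered. The fallback sets out from 6 and 9 and comes back at 13, and it makes the metathesis intramolecular through a temporary silicon tether.
- i-Pr2SiCl2 links O14 of 9 to the primary hydroxyl of 6 and gives the tethered diene F6.
- Ring-closing metathesis gives the 13-membered cyclic alkene F7.
- Hydrogenation gives the saturated silacycle F8.
- HF·pyridine releases the triol F9.
- NaIO4 gives the hydroxy aldehyde F10. Its single hydroxyl is acetylated to give 13.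

## Further compounds
F1 | step 8 | (2S,5S)-2-methyl-5-(2-methylbut-3-en-2-yl)oxolane-2-carbaldehyde | O=C[C@]1(C)CC[C@H](O1)C(C)(C)C=C
F2 | step 8 | (4S,5E)-4-[(1R,2R)-1-acetoxy-2-methylbut-3-enyl]-4-hydroxy-2-methyl-5-{[(2S,5S)-2-methyl-5-(2-methylbut-3-en-2-yl)oxolan-2-yl]methylidene}cyclopent-2-en-1-one | O[C@@]1([C@H](OC(C)=O)[C@H](C)C=C)C=C(C)C(=O)/C1=C/[C@]1(C)CC[C@H](O1)C(C)(C)C=C
F3 | step 8 | (11E)-11,12-didehydro derivative of 17 | O[C@@]12C=C(C)C(=O)/C1=C/[C@]1(C)CC[C@H](O1)C(C)(C)/C=C/[C@@H](C)[C@H]2OC(C)=O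
F4 | step 9 | macrocyclic (14R,15S)-14,15-diol | O[C@@]12C=C(C)C(=O)/C1=C/[C@]1(C)CC[C@H](O1)C(C)(C)CC[C@@H](C)[C@H]2O
F5 | step 9 | 15-hydroxy 14-ketone (15-O-deacetyl target) | O[C@@]12C=C(C)C(=O)/C1=C/[C@]1(C)CC[C@H](O1)C(C)(C)CC[C@@H](C)C2=O
F6 | step 6 | diisopropylsilyl bis-ether joining O14 of 9 and the primary oxygen of 6 | C=C[C@@H](C)[C@@H](O[Si](C(C)C)(C(C)C)OC[C@@H](O)[C@]1(C)CC[C@H](O1)C(C)(C)C=C)c1cc(C)c(C)o1
F7 | step 6 | 13-membered cyclic silyl bis-ether with (E)-C11=C12 | CC(C)[Si]1(C(C)C)OC[C@@H](O)[C@]2(C)CC[C@H](O2)C(C)(C)/C=C/[C@@H](C)[C@@H](O1)c1cc(C)c(C)o1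
F8 | step 6 | saturated 13-membered cyclic silyl bis-ether | CC(C)[Si]1(C(C)C)OC[C@@H](O)[C@]2(C)CC[C@H](O2)C(C)(C)CC[C@@H](C)[C@@H](O1)c1cc(C)c(C)o1
F9 | step 6 | triol (12 without the acetyl group) | OC[C@@H](O)[C@]1(C)CC[C@H](O1)C(C)(C)CC[C@@H](C)[C@@H](O)c1cc(C)c(C)o1
F10 | step 6 | hydroxy aldehyde (13 without the acetyl group) | O=C[C@]1(C)CC[C@H](O1)C(C)(C)CC[C@@H](C)[C@@H](O)c1cc(C)c(C)o1
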